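**Atom labels.** Acid-chain numbering is used throughout: C1 is the carboxyl carbon, C5 the stereocentre, C17 the chain end; C1′–C3′ are the three carbons that lead from C2 to the furan.

## The problem

The target 24 is an open-chain C30 acid whose only ring is a 3-monosubstituted furan that can be bought. No ring has to be closed; the work lies in joining an irregular ten-carbon unit (C4–C9 with the isopropenyl group on C5), a regular ten-carbon unit (C10–C17) and a furan-bearing head (C1–C3, C1′–C3′) without moving any of the six C=C bonds. There is one stereocentre, C5 (R). It lies between two methylene groups, remote from every functional group, so nothing in the molecule can direct its formation and it directs nothing in return; it must be bought or set by a catalyst. C5–H is tertiary and allylic to the isopropenyl group, so strong acid, hot base or migrating metal hydrides could shift the 1,1-disubstituted alkene into the tetrasubstituted position and erase the centre. Three trisubstituted alkenes carry geometry: (7E), (11Z) and the (2Z) α-alkylidene acid, in which the carboxyl group is cis to C2′. This last one is the less stable, angelate-type arrangement, so equilibrating carbonyl olefinations at C2 are excluded. The furan (acid, halogens, peroxides), the 1,5-diene array (cation–olefin cyclisation under acid) and the free acid restrict what may be used late. The enabling feature is that C5 with its isopropenyl group, C4 and the arm C6–C7=C8(CH3)–C9 is the carbon skeleton of (R)-lavandulol 1, with C4 as the hydroxymethyl carbon and C9 as the (E)-methyl group, while C10–C17 is the skeleton of nerol 5. The C9–C10 bond therefore links two allylic methylenes that both arise most naturally as allylic electrophiles, and a removable sulfonyl group on C10 can turn one of them into a nucleophile.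

## Retrosynthesis

**C1–C2.** The carboxyl carbon is removed first: 24 is traced through lithium carboxylate 23 to alkenyllithium 22 and so to the (Z)-alkenyl bromide 21. An olefination across C2=C1′ would favour the wrong (2E) acid. This cut instead makes geometry a matter of retention, since halogen–lithium exchange and carboxylation both keep configuration. 21 has no acidic function and tolerates everything that precedes it. The forward step must exchange bromine faster than it metalates the furan.

**C3–C4.** 21 is cut between C3 and C4 into the C20 bromide 13, used as its Grignard reagent 20, and the allylic dibromide 19. The neighbouring cuts are poorer: C2–C3 would need a one-carbon homologation of the lavandulol-derived terminus, and C4–C5 would destroy the purchased stereocentre. With C3–C4, the nucleophilic carbon is the hydroxymethyl carbon of 1, and the C2=C1′ geometry is prepared beforehand on a nine-carbon fragment. The forward reaction must substitute 19 at its primary allylic carbon, not at C1′, and leave the vinylic bromide alone.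

**The head fragment.** Dibromide 19 comes from allylic alcohol 18 and α-bromo ester 17. The C2=C1′ bond of 17 is a Wittig disconnection to 3-(furan-3-yl)propanal 16. A stabilised α-bromo ylide puts the ester trans to the chain, hence bromine cis to C2′, which is the relationship 21 needs. 16 is reached from furan-3-carbaldehyde 14 by a two-carbon homologation through enal 15. All of this chemistry is done on small, cheap compounds.

**C10–S and the C4 terminus.** Bromide 13 is derived from alcohol 12 and its silyl ether 11. 11 is the reduction product of allylic sulfone 10, so a phenylsulfonyl group is placed retrosynthetically on C10. Putting it on C10 rather than C9 matters for its removal. The allyl unit C10–C11–C12 has one secondary and one fully substituted terminus, so hydride delivery to C10 is favoured and the trisubstituted alkene is kept. A C9 sulfone would give an allyl unit with two secondary termini (C7 and C9). The removal is scheduled before the furan and the vinylic bromide exist.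

**C9–C10, the key cut.** 10 is divided into allylic bromide 4 and lithiated neryl phenyl sulfone 9, made from sulfone 8. This cut falls between two C10 units that map onto commercial monoterpene alcohols, and it forms a bond between sp3 carbons with no alkene created or moved. A cut at C8–C9 or C10–C11 would give non-terpenoid fragments, and an allylic organomagnesium partner would scramble position and geometry. The precursors are far simpler: 4 holds the only stereocentre and 8 the (11Z) alkene. The forward reaction must be α-selective at the anion and SN2-selective at the bromide.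

**The two terpene fragments.** Bromide 4 is traced through allylic alcohol 3 and silyl ether 2 to 1; the (E)-methyl group of the prenyl terminus is the position that allylic oxidation reaches selectively. Sulfone 8 comes from neryl bromide 6 and sodium benzenesulfinate 7, and 6 from nerol 5. No carbon–carbon bond is needed in either fragment.

## Roads not taken

**Alternative 1:** The cut is the furan C3=C4 bond, made last. The acyclic acetal A2 would be closed with the second-generation Grubbs catalyst RuCl2(=CHPh)(PCy3)(H2IMes) to a 2-methoxy-2,5-dihydrofuran. Acid in the same pot would eliminate the alkoxy group and give furan ester A1, and saponification would follow. Its merit is real: the sensitive furan never meets an organolithium, a brominating agent or an oxidant, and in that respect it is better than the chosen plan. Its weak points are these: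
- It spends several steps building a ring that is sold as 14.
- A2 must carry an acid-labile mixed acetal through the whole chain assembly.
- A2 offers the ruthenium carbene six further alkenes, among them the isopropenyl group and the isopropylidene terminus.
- The aromatising acid is a threat to the 1,5-diene array.
- It says nothing about the chain or C5, which would still need something like the present plan.

The chosen plan answers the furan problem by bringing the ring in only for steps 15 and 16, where the reagents are an alkyl Grignard reagent with catalytic copper, t-BuLi at −78 °C and a brief cold acid quench.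

**Alternative 2:** The cut is C4–C5, with creation of the stereocentre. The functionalised dialkylzinc A5 would add to the γ-carbon of the (2E)-2-methylallylic phosphate A4 under (CuOTf)2·C6H6 and a chiral N-heterocyclic carbene. The double bond would shift to become the isopropenyl group and give ester A3. Its merits are that the centre is made catalytically, either enantiomer is accessible, and no chiral-pool supply is needed; in these respects it is better than the chosen plan. Its weak points:
- A4 is not a regular terpenoid. It contains a doubly allylic methylene between its C2=C3 and C5=C6 bonds and must itself be assembled with control of three alkene geometries.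
- The substitution has to create a tertiary centre next to a 2-methyl branch with a functionalised zinc reagent, a combination for which both γ-selectivity and enantioselectivity are uncertain.
- A3 lacks the α-alkylidene unit, and an aldol–dehydration at C2 would favour the (2E) acid.

The chosen plan sets against it a stereocentre of known configuration from the first step and a (2Z) acid made by retention rather than by selectivity.

**Alternative 3:** The cut is C2–C3. The alkylzinc made from iodide A7 would couple, under PdCl2 with bis[2-(diphenylphosphino)phenyl] ether, only with the bromine trans to the chain of the 1,1-dibromoalkene A8. The product is the (Z)-bromoalkene A6, which is the same compound as 21. Its merits: the C2=C1′ geometry comes from a stereospecific choice between two bromines on one carbon, there is no SN2/SN2′ ambiguity, and A8 is one step from aldehyde 16 where 19 needs three. In control of the C2 geometry it is at least as good as the chosen plan. Its weak points: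
- A7 needs a one-carbon homologation of the lavandulol-derived terminus, about three steps on the most valuable intermediate.
- The sp3 zinc reagent brings β-hydride elimination and double substitution as side paths.
- It is a tactic for the head only and still needs a chain assembly.

The chosen plan sets against it a shorter longest linear sequence, with the extra steps placed on the small furan fragment, and keeps this tactic as the fallback for step 15.

Key step: step 6

Assumption: (R)-lavandulol 1 is purchased, or resolved from the racemate with a lipase, in high enantiomeric purity; no step creates or touches C5, so the enantiomeric purity of 24 should equal that of 1.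

## Route

Step 1
Reactants: 1 (R)-lavandulol
Product: 2 tert-butyl(dimethyl){[(2R)-5-methyl-2-(prop-1-en-2-yl)hex-4-en-1-yl]oxy}silane
Conditions: TBSCl, imidazole, DMF, 0 °C → rt
Reagents that add atoms: tert-butyldimethylsilyl chloride, CC(C)(C)[Si](C)(C)Cl
Why: Imidazole-promoted silylation of a primary alcohol; the silyl ether protects C4–OH against the oxidant of step 2, the carbanion of step 6 and LiBHEt3 in step 7, and C5 is not involved.

Step 2
Reactants: 2 tert-butyl(dimethyl){[(2R)-5-methyl-2-(prop-1-en-2-yl)hex-4-en-1-yl]oxy}silane
Product: 3 (2E,5R)-6-{[tert-butyl(dimethyl)silyl]oxy}-2-methyl-5-(prop-1-en-2-yl)hex-2-en-1-ol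
Conditions: SeO2 (cat.), t-BuOOH, salicylic acid (cat.), CH2Cl2, rt; then NaBH4, MeOH, 0 °C
Reagents that add atoms: selenium dioxide, O=[Se]=O (oxygen carrier); tert-butyl hydroperoxide, CC(C)(C)OO (terminal oxygen source)
Why: SeO2 allylic oxidation (ene reaction, then [2,3]-sigmatropic shift, with selenium recycled by t-BuOOH) attacks the more electron-rich trisubstituted alkene at the methyl group trans to the chain, which fixes the (E)-hydroxymethyl geometry that becomes (7E); the borohydride quench returns over-oxidised material to the alcohol level.

Step 3
Reactants: 3 (2E,5R)-6-{[tert-butyl(dimethyl)silyl]oxy}-2-methyl-5-(prop-1-en-2-yl)hex-2-en-1-ol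
Product: 4 tert-butyl{[(2R,4E)-6-bromo-5-methyl-2-(prop-1-en-2-yl)hex-4-en-1-yl]oxy}dimethylsilane
Conditions: CBr4, PPh3, CH2Cl2, 0 °C
Reagents that add atoms: tetrabromomethane, BrC(Br)(Br)Br
Why: Appel bromination turns the primary allylic alcohol into the bromide by SN2 at the alkoxyphosphonium stage under neutral conditions, so neither allylic transposition nor loss of the silyl ether is expected.

Step 4
Reactants: 5 nerol
Product: 6 (2Z)-1-bromo-3,7-dimethylocta-2,6-diene (neryl bromide)
Conditions: PBr3, Et2O, −10 °C
Reagents that add atoms: phosphorus tribromide, BrP(Br)Br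
Why: Bromination of a primary allylic alcohol with PBr3 at low temperature proceeds by SN2 on the phosphite ester and keeps the (2Z) geometry of nerol.

Step 5
Reactants: 6 neryl bromide; 7 sodium benzenesulfinate
Product: 8 {[(2Z)-3,7-dimethylocta-2,6-dien-1-yl]sulfonyl}benzene (neryl phenyl sulfone)
Conditions: DMF, rt
Reagents that add atoms: none
Why: S-alkylation of the ambident sulfinate by a primary allylic bromide (SN2) gives the thermodynamically preferred primary allylic sulfone with unchanged (Z) geometry.

Step 6
Reactants: 8 neryl phenyl sulfone; 4 tert-butyl{[(2R,4E)-6-bromo-5-methyl-2-(prop-1-en-2-yl)hex-4-en-1-yl]oxy}dimethylsilane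
Product: 10 tert-butyl(dimethyl){[(2R,4E,8Z)-5,9,13-trimethyl-7-(phenylsulfonyl)-2-(prop-1-en-2-yl)tetradeca-4,8,12-trien-1-yl]oxy}silane (both epimers at the sulfonyl-bearing carbon, C10 of the acid chain), via lithiated neryl phenyl sulfone 9 (not isolated)
Conditions: n-BuLi, THF, −78 °C; then 4, THF–DMPU, −78 → −20 °C
Reagents that add atoms: none
Why: n-BuLi removes the C10 proton of 8, acidified by the sulfonyl group and the adjacent alkene, and the resulting α-sulfonyl allyl carbanion 9 displaces bromide from the primary allylic carbon C9 of 4 in a direct SN2 reaction that forms the C9–C10 bond. The closest known reaction type is the alkylation of lithiated prenyl-type aryl sulfones with allylic halides, the classical way of linking isoprenoid units. No ring is closed. The only new stereocentre, C10, is formed without control and is deliberately left as an epimer mixture, because step 7 turns it into a methylene group. The step needs α- rather than γ-attack of the ambident anion; charge localisation next to sulfur and the fully substituted γ-carbon C12 secure it. It also needs SN2 rather than SN2′ substitution at the electrophile, which the unhindered CH2Br terminus, set against a γ-carbon C7 shielded by the branched C5–C6 arm, should provide. The (11Z) geometry should persist because the C11=C12 bond of the sulfonyl-stabilised anion keeps its double-bond character at −78 °C, while the (7E) alkene, C5, the silyl ether and the isopropenyl group take no part. A slight excess of cheap 8 and the low temperature limit proton transfer from 10 to 9 and thus a second alkylation.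

Step 7
Reactants: 10 coupled C10 phenylsulfonyl silyl ether
Product: 11 tert-butyl(dimethyl){[(2R,4E,8Z)-5,9,13-trimethyl-2-(prop-1-en-2-yl)tetradeca-4,8,12-trien-1-yl]oxy}silane
Conditions: PdCl2[Ph2P(CH2)3PPh2] (5 mol%), LiBHEt3, THF, 0 °C
Reagents that add atoms: none
Why: Palladium-catalysed reductive desulfonylation of an allylic sulfone: zerovalent palladium formed in situ ionises the allylic C–S bond, LiBHEt3 transfers hydride to palladium and reductive elimination at the less substituted allyl terminus C10 restores the trisubstituted C11=C12 alkene; fast hydride capture under the chelating diphosphine should outrun syn–anti isomerisation so that (11Z) is kept, and both C10 epimers converge on one compound.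

Step 8
Reactants: 11 tert-butyl(dimethyl){[(2R,4E,8Z)-5,9,13-trimethyl-2-(prop-1-en-2-yl)tetradeca-4,8,12-trien-1-yl]oxy}silane
Product: 12 (2R,4E,8Z)-5,9,13-trimethyl-2-(prop-1-en-2-yl)tetradeca-4,8,12-trien-1-ol
Conditions: Bu4NF, THF, 0 °C → rt
Reagents that add atoms: none
Why: Fluoride-induced desilylation driven by the Si–F bond; no other group in 11 responds to the reagent.

Step 9
Reactants: 12 (2R,4E,8Z)-5,9,13-trimethyl-2-(prop-1-en-2-yl)tetradeca-4,8,12-trien-1-ol
Product: 13 (6Z,10E,13R)-14-bromo-2,6,10-trimethyl-13-(prop-1-en-2-yl)tetradeca-2,6,10-triene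
Conditions: CBr4, PPh3, CH2Cl2, 0 °C
Reagents that add atoms: tetrabromomethane, BrC(Br)(Br)Br
Why: Appel bromination under neutral conditions avoids the acid that would start cation–olefin cyclisation of the polyene; substitution occurs at C4, one carbon away from C5, whose configuration is untouched.

Step 10
Reactants: 14 furan-3-carbaldehyde
Product: 15 (2E)-3-(furan-3-yl)prop-2-enal
Conditions: Ph3P=CHCHO, toluene, 80 °C
Reagents that add atoms: (triphenylphosphoranylidene)acetaldehyde, O=CC=P(c1ccccc1)(c1ccccc1)c1ccccc1
Why: Wittig reaction of a stabilised formyl ylide with an aromatic aldehyde gives the (E)-enal and adds both missing carbons (C2′, C1′) in one step.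

Step 11
Reactants: 15 (2E)-3-(furan-3-yl)prop-2-enal
Product: 16 3-(furan-3-yl)propanal
Conditions: Hantzsch ester (diethyl 2,6-dimethyl-1,4-dihydropyridine-3,5-dicarboxylate), (PhCH2)2NH2+ CF3CO2− (cat.), THF, rt
Reagents that add atoms: none
Why: Iminium-catalysed transfer hydrogenation with a Hantzsch ester delivers hydride only to the β-carbon of the enal, so the aldehyde and the furan ring, which a metal-catalysed hydrogenation could attack, are left alone.

Step 12
Reactants: 16 3-(furan-3-yl)propanal
Product: 17 ethyl (2Z)-2-bromo-5-(furan-3-yl)pent-2-enoate
Conditions: Ph3P=CHCO2Et (1.3 equiv), NBS (1.2 equiv), CH2Cl2, −20 °C; then 16, −20 °C → rt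
Reagents that add atoms: ethyl (triphenylphosphoranylidene)acetate, CCOC(=O)C=P(c1ccccc1)(c1ccccc1)c1ccccc1; N-bromosuccinimide, O=C1CCC(=O)N1Br
Why: Wittig olefination with the stabilised α-bromo ylide made in the flask by brominating the ester ylide: as with other stabilised ylides the ester ends up trans to the new chain, so bromine is cis to C2′, the relationship later transcribed into (2Z); the slight excess of ylide consumes all NBS before the furan is introduced.

Step 13
Reactants: 17 ethyl (2Z)-2-bromo-5-(furan-3-yl)pent-2-enoate
Product: 18 (2Z)-2-bromo-5-(furan-3-yl)pent-2-en-1-ol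
Conditions: i-Bu2AlH, CH2Cl2, −78 °C; aq. potassium sodium tartrate (KNaC4H4O6)
Reagents that add atoms: none
Why: i-Bu2AlH reduces the α,β-unsaturated ester by 1,2-addition to the allylic alcohol at −78 °C without touching the vinylic C–Br bond or the alkene geometry.

Step 14
Reactants: 18 (2Z)-2-bromo-5-(furan-3-yl)pent-2-en-1-ol
Product: 19 3-[(3Z)-4,5-dibromopent-3-en-1-yl]furan
Conditions: CBr4, PPh3, CH2Cl2, 0 °C
Reagents that add atoms: tetrabromomethane, BrC(Br)(Br)Br
Why: Appel bromination of the primary allylic alcohol (SN2) under neutral conditions that the 3-alkylfuran tolerates; the vinylic bromide is inert.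

Step 15
Reactants: 13 (6Z,10E,13R)-14-bromo-2,6,10-trimethyl-13-(prop-1-en-2-yl)tetradeca-2,6,10-triene; 19 3-[(3Z)-4,5-dibromopent-3-en-1-yl]furan
Product: 21 3-[(3Z,7R,9E,13Z)-4-bromo-10,14,18-trimethyl-7-(prop-1-en-2-yl)nonadeca-3,9,13,17-tetraen-1-yl]furan, via alkylmagnesium bromide 20 (not isolated)
Conditions: Mg, THF, rt (solution decanted from excess Mg); then 19, Li2CuCl4 (3 mol%), THF, −30 → 0 °C
Reagents that add atoms: none
Why: Kochi-type Li2CuCl4-catalysed coupling of a primary alkyl Grignard reagent with a primary allylic bromide forms C3–C4 by α-substitution; the vinylic bromide does not couple at this temperature, the geometry of 19 is carried into 21, and removing excess Mg prevents reductive elimination of the vicinal dibromide to an allene.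

Step 16
Reactants: 21 3-[(3Z,7R,9E,13Z)-4-bromo-10,14,18-trimethyl-7-(prop-1-en-2-yl)nonadeca-3,9,13,17-tetraen-1-yl]furan
Product: 24 (2Z,5R,7E,11Z)-2-[3-(furan-3-yl)propylidene]-8,12,16-trimethyl-5-(prop-1-en-2-yl)heptadeca-7,11,15-trienoic acid, via alkenyllithium 22 (not isolated), via lithium carboxylate 23 (not isolated)
Conditions: t-BuLi (2.1 equiv), THF, −78 °C; CO2; then cold dilute HCl
Reagents that add atoms: carbon dioxide, O=C=O
Why: Bromine–lithium exchange of an alkenyl bromide with two equivalents of t-BuLi is faster at −78 °C than metalation of the furan and proceeds with retention; the configurationally stable α-alkylalkenyllithium is carboxylated with retention, so bromine cis to C2′ in 21 becomes carboxyl cis to C2′, the (2Z) acid.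

## Compound list

1 | (R)-lavandulol, (2R)-5-methyl-2-(prop-1-en-2-yl)hex-4-en-1-ol | C=C(C)[C@@H](CC=C(C)C)CO | starting material
2 | tert-butyl(dimethyl){[(2R)-5-methyl-2-(prop-1-en-2-yl)hex-4-en-1-yl]oxy}silane | C=C(C)[C@@H](CC=C(C)C)CO[Si](C)(C)C(C)(C)C | intermediate
3 | (2E,5R)-6-{[tert-butyl(dimethyl)silyl]oxy}-2-methyl-5-(prop-1-en-2-yl)hex-2-en-1-ol | C=C(C)[C@@H](C/C=C(\C)CO)CO[Si](C)(C)C(C)(C)C | intermediate
4 | tert-butyl{[(2R,4E)-6-bromo-5-methyl-2-(prop-1-en-2-yl)hex-4-en-1-yl]oxy}dimethylsilane | C=C(C)[C@@H](C/C=C(\C)CBr)CO[Si](C)(C)C(C)(C)C | intermediate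
5 | nerol, (2Z)-3,7-dimethylocta-2,6-dien-1-ol | CC(C)=CCC/C(C)=C\CO | starting material
6 | neryl bromide, (2Z)-1-bromo-3,7-dimethylocta-2,6-diene | CC(C)=CCC/C(C)=C\CBr | intermediate
7 | sodium benzenesulfinate | [Na+].[O-]S(=O)c1ccccc1 | starting material
8 | neryl phenyl sulfone, {[(2Z)-3,7-dimethylocta-2,6-dien-1-yl]sulfonyl}benzene | O=S(=O)(C/C=C(/C)CCC=C(C)C)c1ccccc1 | intermediate
9 | [(2Z)-3,7-dimethyl-1-(phenylsulfonyl)octa-2,6-dien-1-yl]lithium (lithiated neryl phenyl sulfone) | [Li]C(/C=C(/C)CCC=C(C)C)S(=O)(=O)c1ccccc1 | intermediate
10 | tert-butyl(dimethyl){[(2R,4E,8Z)-5,9,13-trimethyl-7-(phenylsulfonyl)-2-(prop-1-en-2-yl)tetradeca-4,8,12-trien-1-yl]oxy}silane, both C7 epimers | C=C(C)[C@@H](C/C=C(\C)CC(/C=C(/C)CCC=C(C)C)S(=O)(=O)c1ccccc1)CO[Si](C)(C)C(C)(C)C | intermediate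
11 | tert-butyl(dimethyl){[(2R,4E,8Z)-5,9,13-trimethyl-2-(prop-1-en-2-yl)tetradeca-4,8,12-trien-1-yl]oxy}silane | C=C(C)[C@@H](C/C=C(\C)CC/C=C(/C)CCC=C(C)C)CO[Si](C)(C)C(C)(C)C | intermediate
12 | (2R,4E,8Z)-5,9,13-trimethyl-2-(prop-1-en-2-yl)tetradeca-4,8,12-trien-1-ol | C=C(C)[C@@H](C/C=C(\C)CC/C=C(/C)CCC=C(C)C)CO | intermediate
13 | (6Z,10E,13R)-14-bromo-2,6,10-trimethyl-13-(prop-1-en-2-yl)tetradeca-2,6,10-triene | C=C(C)[C@@H](C/C=C(\C)CC/C=C(/C)CCC=C(C)C)CBr | intermediate
14 | furan-3-carbaldehyde | O=Cc1ccoc1 | starting material
15 | (2E)-3-(furan-3-yl)prop-2-enal | O=C/C=C/c1ccoc1 | intermediate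
16 | 3-(furan-3-yl)propanal | O=CCCc1ccoc1 | intermediate
17 | ethyl (2Z)-2-bromo-5-(furan-3-yl)pent-2-enoate | CCOC(=O)/C(Br)=C/CCc1ccoc1 | intermediate
18 | (2Z)-2-bromo-5-(furan-3-yl)pent-2-en-1-ol | OC/C(Br)=C/CCc1ccoc1 | intermediate
19 | 3-[(3Z)-4,5-dibromopent-3-en-1-yl]furan | BrC/C(Br)=C/CCc1ccoc1 | intermediate
20 | bromo[(2R,4E,8Z)-5,9,13-trimethyl-2-(prop-1-en-2-yl)tetradeca-4,8,12-trien-1-yl]magnesium | C=C(C)[C@@H](C/C=C(\C)CC/C=C(/C)CCC=C(C)C)C[Mg]Br | intermediate
21 | 3-[(3Z,7R,9E,13Z)-4-bromo-10,14,18-trimethyl-7-(prop-1-en-2-yl)nonadeca-3,9,13,17-tetraen-1-yl]furan | C=C(C)[C@@H](C/C=C(\C)CC/C=C(/C)CCC=C(C)C)CC/C(Br)=C/CCc1ccoc1 | intermediate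
22 | [(3E,7R,9E,13Z)-1-(furan-3-yl)-10,14,18-trimethyl-7-(prop-1-en-2-yl)nonadeca-3,9,13,17-tetraen-4-yl]lithium (geometry of 21 retained; the descriptor changes because lithium ranks below carbon) | C=C(C)[C@@H](C/C=C(\C)CC/C=C(/C)CCC=C(C)C)CC/C([Li])=C/CCc1ccoc1 | intermediate
23 | lithium (2Z,5R,7E,11Z)-2-[3-(furan-3-yl)propylidene]-8,12,16-trimethyl-5-(prop-1-en-2-yl)heptadeca-7,11,15-trienoate | C=C(C)[C@@H](C/C=C(\C)CC/C=C(/C)CCC=C(C)C)CC/C(=C/CCc1ccoc1)C(=O)[O-].[Li+] | intermediate
24 | (2Z,5R,7E,11Z)-2-[3-(furan-3-yl)propylidene]-8,12,16-trimethyl-5-(prop-1-en-2-yl)heptadeca-7,11,15-trienoic acid | C=C(C)[C@@H](C/C=C(\C)CC/C=C(/C)CCC=C(C)C)CC/C(=C/CCc1ccoc1)C(=O)O | target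

## Step count and risks

Total: 16 steps. Longest linear sequence: 9 steps from 1 (steps 1, 2, 3, 6, 7, 8, 9, 15, 16). The sulfone branch (steps 4, 5) and the furan branch (steps 10–14) are convergent.

**Step 6 (key step).** The most likely failures are competing γ-alkylation of the ambident anion, SN2′ attack on the bromide, a second alkylation after proton transfer from product to carbanion, and 1,4-elimination of HBr from 4 with the carbanion acting as a base. The fallback keeps the C9–C10 bond but changes the umpolung device. It sets out from nerol 5 and bromide 4 and returns at 11. Nerol 5 would be converted with N-chlorosuccinimide and Me2S into neryl chloride F3. With reactive barium (from BaI2 and two equivalents of lithium biphenylide, THF, −78 °C) this should give nerylbarium chloride F4. Allylbarium reagents of this type keep their double-bond geometry at −78 °C and couple with allylic halides α to α′, so addition of 4 should give 11 directly, bypassing 8, 10 and step 7.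

**Step 2.** Poor site selectivity is the main risk: oxidation at the isopropenyl methyl group or at the tertiary allylic C5–H, besides over-oxidation to the enal stage. The fallback sets out from 2 and returns at 4. Epoxidation with m-chloroperbenzoic acid (CH2Cl2, −20 °C), which discriminates trisubstituted from 1,1-disubstituted alkenes well, would give tert-butyl{[(2R)-2-[(3,3-dimethyloxiran-2-yl)methyl]-3-methylbut-3-en-1-yl]oxy}dimethylsilane F1. Base-induced epoxide opening with Al(Oi-Pr)3 in hot toluene would give (5R)-6-{[tert-butyl(dimethyl)silyl]oxy}-2-methyl-5-(prop-1-en-2-yl)hex-1-en-3-ol F2. PBr3 with a trace of pyridine in Et2O at −10 °C should then deliver the rearranged primary (E)-allylic bromide 4 by SN2′ substitution.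

**Step 7.** Erosion of the (11Z) geometry through syn–anti interconversion of the π-allylpalladium intermediate, or hydride delivery to C12 with transposition of the alkene, would give inseparable isomers. The fallback leaves the palladium π-allyl pathway altogether: 10 would be treated with Li in EtNH2–THF at −78 °C. This is single-electron cleavage of the C–S bond and protonation of the allyl anion at the less substituted carbon, the classical polyprenyl desulfonylation. It leads from 10 directly to 11 and makes no new compound (F0). The silyl ether and the isolated alkenes should tolerate it, and the furan is not yet present.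

**Step 15.** Attack of the organocopper intermediate at C1′ (SN2′) with loss of the alkene geometry, or homocoupling, would waste the C20 fragment. The fallback changes the bond that is formed, from C3–C4 by allylic substitution to C2–C3 by a stereospecific cross-coupling. It sets out from 13 and 16 and returns at 21. Grignard reagent 20, made from 13 as in step 15, would be quenched with paraformaldehyde to give (3S,5E,9Z)-6,10,14-trimethyl-3-(prop-1-en-2-yl)pentadeca-5,9,13-trien-1-ol F5. I2, PPh3 and imidazole would convert it into (6Z,10E,13S)-15-iodo-2,6,10-trimethyl-13-(prop-1-en-2-yl)pentadeca-2,6,10-triene F6. Aldehyde 16 with CBr4 and PPh3 would give 3-(4,4-dibromobut-3-en-1-yl)furan F7. Iodine–lithium exchange of F6 (t-BuLi, Et2O, −78 °C), transmetalation with ZnBr2 and coupling with F7 under PdCl2[(2-Ph2PC6H4)2O] should replace only the bromine trans to the chain and give 21.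

**Step 16.** Protonation of the alkenyllithium by adventitious acid or by the furan α-position, or competing metalation of the furan by t-BuLi, would give reduced or doubly carboxylated material. The fallback avoids organolithium chemistry and sets out from 21, returning at 24. Palladium-catalysed alkoxycarbonylation (PdCl2(PPh3)2 (cat.), CO at 1 atm, EtOH, Et3N, 60 °C) proceeds with retention at the alkenyl carbon and should give ethyl (2Z,5R,7E,11Z)-2-[3-(furan-3-yl)propylidene]-8,12,16-trimethyl-5-(prop-1-en-2-yl)heptadeca-7,11,15-trienoate F8. Saponification with LiOH in THF–H2O at 40 °C should then give 24.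

## Further compounds

F1 | step 2 | tert-butyl{[(2R)-2-[(3,3-dimethyloxiran-2-yl)methyl]-3-methylbut-3-en-1-yl]oxy}dimethylsilane (both epoxide epimers) | C=C(C)[C@@H](CC1OC1(C)C)CO[Si](C)(C)C(C)(C)C
F2 | step 2 | (5R)-6-{[tert-butyl(dimethyl)silyl]oxy}-2-methyl-5-(prop-1-en-2-yl)hex-1-en-3-ol (both C3 epimers) | C=C(C)[C@@H](CC(O)C(C)=C)CO[Si](C)(C)C(C)(C)C
F3 | step 6 | neryl chloride, (2Z)-1-chloro-3,7-dimethylocta-2,6-diene | CC(C)=CCC/C(C)=C\CCl
F4 | step 6 | nerylbarium chloride, chloro[(2Z)-3,7-dimethylocta-2,6-dien-1-yl]barium | CC(C)=CCC/C(C)=C\C[Ba]Cl
F0 | step 7 | none | none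
F5 | step 15 | (3S,5E,9Z)-6,10,14-trimethyl-3-(prop-1-en-2-yl)pentadeca-5,9,13-trien-1-ol | C=C(C)[C@@H](C/C=C(\C)CC/C=C(/C)CCC=C(C)C)CCO
F6 | step 15 | (6Z,10E,13S)-15-iodo-2,6,10-trimethyl-13-(prop-1-en-2-yl)pentadeca-2,6,10-triene | C=C(C)[C@@H](C/C=C(\C)CC/C=C(/C)CCC=C(C)C)CCI
F7 | step 15 | 3-(4,4-dibromobut-3-en-1-yl)furan | BrC(Br)=CCCc1ccoc1
F8 | step 16 | ethyl (2Z,5R,7E,11Z)-2-[3-(furan-3-yl)propylidene]-8,12,16-trimethyl-5-(prop-1-en-2-yl)heptadeca-7,11,15-trienoate | C=C(C)[C@@H](C/C=C(\C)CC/C=C(/C)CCC=C(C)C)CC/C(=C/CCc1ccoc1)C(=O)OCC
A1 | alternative 1 | methyl (2Z,5R,7E,11Z)-2-[3-(furan-3-yl)propylidene]-8,12,16-trimethyl-5-(prop-1-en-2-yl)heptadeca-7,11,15-trienoate | C=C(C)[C@@H](C/C=C(\C)CC/C=C(/C)CCC=C(C)C)CC/C(=C/CCc1ccoc1)C(=O)OC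
A2 | alternative 1 | methyl (2Z,5R,7E,11Z)-2-{4-[(1-methoxyprop-2-en-1-yl)oxymethyl]pent-4-en-1-ylidene}-8,12,16-trimethyl-5-(prop-1-en-2-yl)heptadeca-7,11,15-trienoate (both acetal epimers) | C=C(C)[C@@H](C/C=C(\C)CC/C=C(/C)CCC=C(C)C)CC/C(=C/CCC(=C)COC(OC)C=C)C(=O)OC
A3 | alternative 2 | ethyl (5R,7E,11Z)-8,12,16-trimethyl-5-(prop-1-en-2-yl)heptadeca-7,11,15-trienoate | C=C(C)[C@@H](C/C=C(\C)CC/C=C(/C)CCC=C(C)C)CCCC(=O)OCC
A4 | alternative 2 | diethyl (2E,5E,9Z)-2,6,10,14-tetramethylpentadeca-2,5,9,13-tetraen-1-yl phosphate | CCOP(=O)(OCC)OC/C(C)=C/C/C=C(\C)CC/C=C(/C)CCC=C(C)C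
A5 | alternative 2 | bis(4-ethoxy-4-oxobutyl)zinc | CCOC(=O)CCC[Zn]CCCC(=O)OCC
A6 | alternative 3 | 3-[(3Z,7R,9E,13Z)-4-bromo-10,14,18-trimethyl-7-(prop-1-en-2-yl)nonadeca-3,9,13,17-tetraen-1-yl]furan | C=C(C)[C@@H](C/C=C(\C)CC/C=C(/C)CCC=C(C)C)CC/C(Br)=C/CCc1ccoc1
A7 | alternative 3 | (6Z,10E,13S)-15-iodo-2,6,10-trimethyl-13-(prop-1-en-2-yl)pentadeca-2,6,10-triene | C=C(C)[C@@H](C/C=C(\C)CC/C=C(/C)CCC=C(C)C)CCI
A8 | alternative 3 | 3-(4,4-dibromobut-3-en-1-yl)furan | BrC(Br)=CCCc1ccoc1
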